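**Retrosynthetic overview**

1. Skeleton numbering used throughout: C1 (ketone), C2=C3 (furanone alkene; the ring oxygen joins C3 and C10), C4(–C15H2OH)=C5, C6 (lactone O), C7, C8 (crotonate), C9H2, C10(–C14H3), C11(=C13H2)–C12(=O).
2. Feature and key disconnection: the C3–C4 sp2–sp2 single bond between the vinylogous acyl carbon C3 of the 3(2H)-furanone ring (O, C3, C2, C1, C10) and C4 of the C4=C5 alkene. This bond lies in the nine-membered oxa-bridged ring (C3 to C10 plus the ring oxygen; ten-membered carbocycle C1–C10). It is cut to a C3 methylthio group and a C4 tributylstannyl group cis to C6.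
3. The stannane comes from the C4≡C5 alkyne by C15-hydroxyl-directed trans-hydrostannation after O8 crotonylation. The C7–C8 bond and the C7 and C8 stereocentres come from a zinc Barbier reaction of the C8 aldehyde of the methylthiofuranone with a (6R)-3-(bromomethyl)-5-alkynylbutenolide.
4. Fragments: the furanone aldehyde from (R)-citramalic acid (C10) via a methyl ketone, CS2/MeI and addition–elimination ring closure; the butenolide bromide from 2-butyne-1,4-diol via trans-hydroalumination/iodination, enantioselective alkynylation (C6) and carbonylative lactonisation.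
5. Ring order: furanone ring, then butenolide ring (it becomes the methylene lactone in the Barbier step), nine-membered ring last.

Key step: step 20

Remark: in step 12 the (S,S) antipode of ProPhenol is written on the assumption that it gives the 6R carbinol; if it delivers the alkynyl group to the other aldehyde face, its mirror image is used.

**Fragment A: furanone aldehyde (steps 1–8)**

Step 1
Reactants: 1 (R)-citramalic acid; 2 2,2-dimethoxypropane
Product: 3 2-[(4R)-2,2,4-trimethyl-5-oxo-1,3-dioxolan-4-yl]acetic acid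
Conditions: 2,2-dimethoxypropane (excess), TsOH·H2O (cat.), rt
Reagents that add atoms: 2,2-dimethoxypropane, COC(C)(C)OC
Why: Acid-catalysed transacetalisation closes the α-hydroxy acid to the five-membered 1,3-dioxolan-4-one and leaves the β-carboxyl free, without touching the quaternary stereocentre (the future C10).

Step 2
Reactants: 3 dioxolanone acid
Product: 5 (3R)-3-hydroxy-3-methyloxolan-2-one, via hydroxyethyl dioxolanone 4 (not isolated)
Conditions: BH3·SMe2, THF, 0 °C to rt; MeOH; then TsOH (cat.), CH2Cl2, rt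
Reagents that add atoms: none
Why: Borane reduces the free carboxylic acid much faster than the dioxolanone carbonyl (chemoselective borane reduction), and the primary alcohol then transacylates under acid to the γ-lactone with loss of acetone.

Step 3
Reactants: 5 hydroxy lactone; 6 N,O-dimethylhydroxylamine hydrochloride
Product: 7 (2R)-2,4-dihydroxy-N-methoxy-N,2-dimethylbutanamide
Conditions: MeNH(OMe)·HCl, Me3Al, CH2Cl2, 0 °C to rt; aq. KNaC4H4O6 work-up; used at once
Reagents that add atoms: N,O-dimethylhydroxylamine hydrochloride, CNOC.Cl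
Why: Weinreb aminolysis of the lactone by the aluminium amide opens the ring to the hydroxy amide, which is silylated directly so that it cannot close back.

Step 4
Reactants: 7 dihydroxy Weinreb amide; 8 triethylsilyl trifluoromethanesulfonate
Product: 9 (2R)-N-methoxy-N,2-dimethyl-2,4-bis(triethylsilyloxy)butanamide
Conditions: TESOTf (2.5 equiv), 2,6-lutidine, CH2Cl2, −78 to 0 °C
Reagents that add atoms: triethylsilyl trifluoromethanesulfonate, CC[Si](CC)(CC)OS(=O)(=O)C(F)(F)F
Why: Silyl triflate silylation caps both the primary and the tertiary hydroxyl, which blocks relactonisation and later xanthate formation with CS2.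

Step 5
Reactants: 9 bis-silyl Weinreb amide; 10 methylmagnesium bromide
Product: 11 (3R)-3-methyl-3,5-bis(triethylsilyloxy)pentan-2-one
Conditions: MeMgBr, THF, 0 °C to rt; aq. NH4Cl
Reagents that add atoms: methylmagnesium bromide, C[Mg]Br
Why: Weinreb ketone synthesis: the chelated tetrahedral adduct holds until work-up, so the addition stops at the methyl ketone (C1, C2).

Step 6
Reactants: 11 methyl ketone; 12 carbon disulfide; 13 iodomethane
Product: 15 (4R)-4-methyl-1,1-bis(methylsulfanyl)-4,6-bis(triethylsilyloxy)hex-1-en-3-one, via dilithium enedithiolate 14 (not isolated)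
Conditions: LiN(SiMe3)2 (1.1 equiv), THF, −78 °C; CS2; LiN(SiMe3)2 (1.1 equiv); MeI (2.5 equiv), −78 °C to rt
Reagents that add atoms: carbon disulfide, S=C=S; iodomethane, CI
Why: α-Oxo ketene dithioacetal formation: the methyl group is the only enolisable position, its enolate adds to CS2, and double S-methylation installs C3 with both methylthio groups.

Step 7
Reactants: 15 ketene dithioacetal
Product: 17 (2R)-2-(2-hydroxyethyl)-2-methyl-5-(methylsulfanyl)furan-3(2H)-one, via dihydroxy ketene dithioacetal 16 (not isolated)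
Conditions: HF·pyridine, THF, 0 °C to rt; then camphorsulfonic acid (cat.), CH2Cl2 (dry), rt
Reagents that add atoms: none
Why: After fluoride desilylation the tertiary hydroxyl adds to the acid-activated push–pull alkene and methanethiol is lost (intramolecular addition–elimination on an α-oxo ketene dithioacetal, the reaction type that gives 2-methylthiochromones), which closes the five-membered furanone in preference to a seven-membered ring through the primary hydroxyl.

Step 8
Reactants: 17 furanone alcohol
Product: 18 2-[(2R)-2-methyl-5-(methylsulfanyl)-3-oxo-2,3-dihydrofuran-2-yl]acetaldehyde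
Conditions: Dess–Martin periodinane, NaHCO3, CH2Cl2, 0 °C to rt; used without storage
Reagents that add atoms: none
Why: Dess–Martin oxidation under buffered, base-free conditions gives the C8 aldehyde without oxidising the conjugated sulfide and without β-elimination of the furanone oxygen.

**Fragment B: butenolide bromide (steps 9–15)**

Step 9
Reactants: 19 2-butyne-1,4-diol; 20 4-methoxybenzyl chloride
Product: 21 4-[(4-methoxyphenyl)methoxy]but-2-yn-1-ol
Conditions: diol (3 equiv), NaH (1 equiv), PMBCl (1 equiv), Bu4NI (cat.), THF/DMF, 0 °C to rt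
Reagents that add atoms: 4-methoxybenzyl chloride, COc1ccc(CCl)cc1
Why: Williamson etherification with the diol in excess gives the mono-ether, so the two ends (future C6 and C13) are told apart.

Step 10
Reactants: 21 mono-PMB butynediol; 22 iodine
Product: 24 (2Z)-3-iodo-4-[(4-methoxyphenyl)methoxy]but-2-en-1-ol, via cyclic alkenylaluminate 23 (not isolated)
Conditions: NaAlH2(OCH2CH2OMe)2, THF, 0 °C; EtOAc; then I2, −78 to 0 °C
Reagents that add atoms: iodine, II
Why: Hydroxyl-directed trans-hydroalumination puts hydride on the proximal carbon (C7) and aluminium on the distal carbon (C11) in a five-membered aluminate, and iodinolysis with retention gives the iodide cis to the carbinol carbon.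

Step 11
Reactants: 24 (Z)-iodo allylic alcohol
Product: 25 (2Z)-3-iodo-4-[(4-methoxyphenyl)methoxy]but-2-enal
Conditions: MnO2 (activated, excess), CH2Cl2, rt, dark
Reagents that add atoms: none
Why: Allylic oxidation with MnO2 gives the enal (C6 aldehyde) under neutral conditions that should keep the Z geometry.

Step 12
Reactants: 25 (Z)-iodo enal; 26 tert-butyldimethyl(prop-2-yn-1-yloxy)silane
Product: 28 (2Z,4R)-7-(tert-butyldimethylsilyloxy)-2-iodo-1-[(4-methoxyphenyl)methoxy]hept-2-en-5-yn-4-ol, via alkynyl(methyl)zinc 27 (not isolated)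
Conditions: 26 (3 equiv), Me2Zn (3 equiv), (S,S)-ProPhenol (20 mol %), Ph3P=O (40 mol %), toluene, 0 °C; then 25, 0 to 4 °C
Reagents that add atoms: tert-butyldimethyl(prop-2-yn-1-yloxy)silane, C#CCO[Si](C)(C)C(C)(C)C
Why: Zinc–ProPhenol-catalysed enantioselective alkynylation of an enal: the dinuclear zinc catalyst delivers the alkynyl group to one face of the aldehyde and sets C6 (R here), the centre that later controls C7 and C8.

Step 13
Reactants: 28 iodo dienynol; 29 carbon monoxide
Product: 30 (5R)-5-[3-(tert-butyldimethylsilyloxy)prop-1-yn-1-yl]-3-{[(4-methoxyphenyl)methoxy]methyl}furan-2(5H)-one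
Conditions: Pd(PPh3)4 (5 mol %), CO (1 atm), K2CO3, THF, 40 °C
Reagents that add atoms: carbon monoxide, [C-]#[O+]
Why: Zerovalent palladium inserts into the alkenyl C–I bond, CO insertion gives the acylpalladium and the cis C6 hydroxyl captures it (carbonylative lactonisation of a (Z)-3-iodoallylic alcohol), while solid carbonate in THF is weak enough to leave the doubly activated C6–H in place.

Step 14
Reactants: 30 PMB butenolide
Product: 31 (5R)-5-[3-(tert-butyldimethylsilyloxy)prop-1-yn-1-yl]-3-(hydroxymethyl)furan-2(5H)-one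
Conditions: DDQ, CH2Cl2/pH 7 buffer, 0 °C to rt
Reagents that add atoms: none
Why: Oxidative cleavage of the PMB ether by DDQ frees the C13 hydroxyl under neutral conditions and leaves the silyl ether, alkyne and butenolide alone.

Step 15
Reactants: 31 hydroxymethyl butenolide; 32 tetrabromomethane
Product: 33 (5R)-3-(bromomethyl)-5-[3-(tert-butyldimethylsilyloxy)prop-1-yn-1-yl]furan-2(5H)-one
Conditions: CBr4, PPh3, CH2Cl2, 0 °C
Reagents that add atoms: tetrabromomethane, BrC(Br)(Br)Br
Why: Appel bromination converts the primary allylic alcohol into the bromide without base, so the C6 centre is not put at risk.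

**Union and end game (steps 16–20)**

Step 16
Reactants: 33 bromomethyl butenolide; 18 furanone aldehyde
Product: 35 (4S,5R)-5-[3-(tert-butyldimethylsilyloxy)prop-1-yn-1-yl]-4-{(1R)-1-hydroxy-2-[(2R)-2-methyl-5-(methylsulfanyl)-3-oxo-2,3-dihydrofuran-2-yl]ethyl}-3-methylideneoxolan-2-one, via allylzinc bromide 34 (not isolated)
Conditions: Zn (activated), THF/sat. aq. NH4Cl, 0 °C to rt; 33 (1.5 equiv)
Reagents that add atoms: none
Why: Zinc inserts into the allylic C–Br bond and the allylzinc reacts at its γ-carbon C7 with the aldehyde through a closed chair transition state (Barbier 2-(alkoxycarbonyl)allylation with a 3-(bromomethyl)butenolide, SE2′), so that the ring-locked geometry (C6 trans to the CH2Zn group) with the aldehyde chain equatorial sets the C7/C8 anti relation (8R) and attack on the butenolide face opposite the C6 alkynyl group sets C7 trans to C6 (7S), the vinylogous thioester carbonyl being far less electrophilic than the aldehyde.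

Step 17
Reactants: 35 Barbier adduct; 36 (E)-crotonic anhydride
Product: 37 (1R)-1-{(2R,3S)-2-[3-(tert-butyldimethylsilyloxy)prop-1-yn-1-yl]-4-methylidene-5-oxooxolan-3-yl}-2-[(2R)-2-methyl-5-(methylsulfanyl)-3-oxo-2,3-dihydrofuran-2-yl]ethyl (2E)-but-2-enoate
Conditions: (E)-crotonic anhydride, DMAP (cat.), iPr2NEt, CH2Cl2, 0 °C to rt
Reagents that add atoms: (E)-crotonic anhydride, C/C=C/C(=O)OC(=O)/C=C/C
Why: DMAP-catalysed acylation with the anhydride esterifies the C8 hydroxyl, and avoiding the acid chloride/amine pair avoids the vinylketene path that would shift the crotonate double bond out of conjugation.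

Step 18
Reactants: 37 silyl ether crotonate
Product: 38 (1R)-1-[(2R,3S)-2-(3-hydroxyprop-1-yn-1-yl)-4-methylidene-5-oxooxolan-3-yl]-2-[(2R)-2-methyl-5-(methylsulfanyl)-3-oxo-2,3-dihydrofuran-2-yl]ethyl (2E)-but-2-enoate
Conditions: HF·pyridine, pyridine, THF, 0 °C to rt
Reagents that add atoms: none
Why: Buffered fluoride desilylation frees the C15 hydroxyl without base strong enough to attack the methylene lactone or the crotonate.

Step 19
Reactants: 38 propargylic alcohol; 39 tributyltin hydride
Product: 40 (1R)-1-{(2R,3S)-2-[(1Z)-3-hydroxy-2-(tributylstannyl)prop-1-en-1-yl]-4-methylidene-5-oxooxolan-3-yl}-2-[(2R)-2-methyl-5-(methylsulfanyl)-3-oxo-2,3-dihydrofuran-2-yl]ethyl (2E)-but-2-enoate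
Conditions: [Cp*RuCl]4 (2.5 mol %), Bu3SnH (1.1 equiv, slow addition), CH2Cl2, rt
Reagents that add atoms: tributyltin hydride, CCCC[SnH](CCCC)CCCC
Why: Hydroxyl-directed ruthenium-catalysed trans-hydrostannation: the free C15 hydroxyl hydrogen-bonds to the chloride on ruthenium, tin goes to the proximal carbon C4 and hydrogen to C5 from the opposite side, so tin ends cis to C6, and the catalyst is selective for the alkyne over the two electron-poor alkenes.

Step 20
Reactants: 40 methylthiofuranone alkenylstannane
Product: 41 CNP0225232.1, (4Z,6S,7S,8R,10R)-8-[(2E)-but-2-enoyloxy]-15-hydroxy-1-oxo-3,10-epoxygermacra-2,4,11(13)-trien-12,6-olide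
Conditions: Pd2(dba)3 (10 mol %), tri(2-furyl)phosphine (40 mol %), copper thiophene-2-carboxylate (3 equiv), THF (degassed, about 1 mM, slow addition of 40), rt to 50 °C
Reagents that add atoms: none
Why: Zerovalent palladium, helped by the monovalent copper carboxylate that binds the sulfur of the vinylogous thioester, inserts into the C3–S bond, the C4 alkenyl group passes from tin to palladium with retention while the carboxylate takes up tin and copper takes up the thiolate, and reductive elimination joins C3 to C4. The closest known reaction is the Liebeskind–Srogl coupling of thioesters, heteroaryl thioethers and β-alkylthio enones with organostannanes under neutral, base-free conditions. The ring closes in an endo mode to the nine-membered oxa-bridged ring (ten-membered carbocycle C1–C10), the two reacting ends being the termini of one chain that is already bent by the Z alkene, the trans-fused lactone and the quaternary C10. No stereocentre is formed; the step needs retention of the C4=C5 geometry, which alkenyl transfer from tin gives, and ring closure in preference to oligomerisation, which high dilution with slow addition and the pre-bent chain favour. The methylene lactone, the crotonate, the ketone and the free C15 hydroxyl should be spared because no base, hydride or strong nucleophile is present. The C6 descriptor changes from R in 40 to S in 41 only because tin leaves the CIP ranking, not by inversion.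

**Compound list**

1 | (R)-citramalic acid | C[C@@](O)(CC(=O)O)C(=O)O | starting material
2 | 2,2-dimethoxypropane | COC(C)(C)OC | starting material
3 | 2-[(4R)-2,2,4-trimethyl-5-oxo-1,3-dioxolan-4-yl]acetic acid | C[C@]1(CC(=O)O)OC(C)(C)OC1=O | intermediate
4 | (5R)-5-(2-hydroxyethyl)-2,2,5-trimethyl-1,3-dioxolan-4-one | C[C@]1(CCO)OC(C)(C)OC1=O | intermediate
5 | (3R)-3-hydroxy-3-methyloxolan-2-one | C[C@@]1(O)CCOC1=O | intermediate
6 | N,O-dimethylhydroxylamine hydrochloride | CNOC.Cl | starting material
7 | (2R)-2,4-dihydroxy-N-methoxy-N,2-dimethylbutanamide | C[C@@](O)(CCO)C(=O)N(C)OC | intermediate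
8 | triethylsilyl trifluoromethanesulfonate | CC[Si](CC)(CC)OS(=O)(=O)C(F)(F)F | starting material
9 | (2R)-N-methoxy-N,2-dimethyl-2,4-bis(triethylsilyloxy)butanamide | C[C@@](O[Si](CC)(CC)CC)(CCO[Si](CC)(CC)CC)C(=O)N(C)OC | intermediate
10 | methylmagnesium bromide | C[Mg]Br | starting material
11 | (3R)-3-methyl-3,5-bis(triethylsilyloxy)pentan-2-one | C[C@@](O[Si](CC)(CC)CC)(CCO[Si](CC)(CC)CC)C(C)=O | intermediate
12 | carbon disulfide | S=C=S | starting material
13 | iodomethane | CI | starting material
14 | dilithium (4R)-4-methyl-3-oxo-4,6-bis(triethylsilyloxy)hex-1-ene-1,1-bis(thiolate) | C[C@@](O[Si](CC)(CC)CC)(CCO[Si](CC)(CC)CC)C(=O)C=C([S-])[S-].[Li+].[Li+] | intermediate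
15 | (4R)-4-methyl-1,1-bis(methylsulfanyl)-4,6-bis(triethylsilyloxy)hex-1-en-3-one | C[C@@](O[Si](CC)(CC)CC)(CCO[Si](CC)(CC)CC)C(=O)C=C(SC)SC | intermediate
16 | (4R)-4,6-dihydroxy-4-methyl-1,1-bis(methylsulfanyl)hex-1-en-3-one | C[C@@](O)(CCO)C(=O)C=C(SC)SC | intermediate
17 | (2R)-2-(2-hydroxyethyl)-2-methyl-5-(methylsulfanyl)furan-3(2H)-one | C[C@]1(CCO)OC(SC)=CC1=O | intermediate
18 | 2-[(2R)-2-methyl-5-(methylsulfanyl)-3-oxo-2,3-dihydrofuran-2-yl]acetaldehyde | C[C@]1(CC=O)OC(SC)=CC1=O | intermediate
19 | 2-butyne-1,4-diol | OCC#CCO | starting material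
20 | 4-methoxybenzyl chloride | COc1ccc(CCl)cc1 | starting material
21 | 4-[(4-methoxyphenyl)methoxy]but-2-yn-1-ol | COc1ccc(COCC#CCO)cc1 | intermediate
22 | iodine | II | starting material
23 | sodium bis(2-methoxyethoxy)aluminate with aluminium in a five-membered ring (O–CH2–CH=C–Al), the ring carbon on aluminium bearing CH2OPMB | [Na+].COCCO[Al-]1(OCCOC)OCC=C1COCc1ccc(OC)cc1 | intermediate
24 | (2Z)-3-iodo-4-[(4-methoxyphenyl)methoxy]but-2-en-1-ol | OC/C=C(\I)COCc1ccc(OC)cc1 | intermediate
25 | (2Z)-3-iodo-4-[(4-methoxyphenyl)methoxy]but-2-enal | O=C/C=C(\I)COCc1ccc(OC)cc1 | intermediate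
26 | tert-butyldimethyl(prop-2-yn-1-yloxy)silane | C#CCO[Si](C)(C)C(C)(C)C | starting material
27 | methyl[3-(tert-butyldimethylsilyloxy)prop-1-yn-1-yl]zinc | C[Zn]C#CCO[Si](C)(C)C(C)(C)C | intermediate
28 | (2Z,4R)-7-(tert-butyldimethylsilyloxy)-2-iodo-1-[(4-methoxyphenyl)methoxy]hept-2-en-5-yn-4-ol | O[C@@H](C#CCO[Si](C)(C)C(C)(C)C)/C=C(\I)COCc1ccc(OC)cc1 | intermediate
29 | carbon monoxide | [C-]#[O+] | starting material
30 | (5R)-5-[3-(tert-butyldimethylsilyloxy)prop-1-yn-1-yl]-3-{[(4-methoxyphenyl)methoxy]methyl}furan-2(5H)-one | O=C1O[C@@H](C#CCO[Si](C)(C)C(C)(C)C)C=C1COCc1ccc(OC)cc1 | intermediate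
31 | (5R)-5-[3-(tert-butyldimethylsilyloxy)prop-1-yn-1-yl]-3-(hydroxymethyl)furan-2(5H)-one | O=C1O[C@@H](C#CCO[Si](C)(C)C(C)(C)C)C=C1CO | intermediate
32 | tetrabromomethane | BrC(Br)(Br)Br | starting material
33 | (5R)-3-(bromomethyl)-5-[3-(tert-butyldimethylsilyloxy)prop-1-yn-1-yl]furan-2(5H)-one | O=C1O[C@@H](C#CCO[Si](C)(C)C(C)(C)C)C=C1CBr | intermediate
34 | {[(5R)-5-[3-(tert-butyldimethylsilyloxy)prop-1-yn-1-yl]-2-oxo-2,5-dihydrofuran-3-yl]methyl}zinc bromide | O=C1O[C@@H](C#CCO[Si](C)(C)C(C)(C)C)C=C1C[Zn]Br | intermediate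
35 | (4S,5R)-5-[3-(tert-butyldimethylsilyloxy)prop-1-yn-1-yl]-4-{(1R)-1-hydroxy-2-[(2R)-2-methyl-5-(methylsulfanyl)-3-oxo-2,3-dihydrofuran-2-yl]ethyl}-3-methylideneoxolan-2-one (6R,7S,8R,10R) | C=C1C(=O)O[C@@H](C#CCO[Si](C)(C)C(C)(C)C)[C@@H]1[C@H](O)C[C@@]2(C)OC(SC)=CC2=O | intermediate
36 | (E)-crotonic anhydride | C/C=C/C(=O)OC(=O)/C=C/C | starting material
37 | (1R)-1-{(2R,3S)-2-[3-(tert-butyldimethylsilyloxy)prop-1-yn-1-yl]-4-methylidene-5-oxooxolan-3-yl}-2-[(2R)-2-methyl-5-(methylsulfanyl)-3-oxo-2,3-dihydrofuran-2-yl]ethyl (2E)-but-2-enoate | C=C1C(=O)O[C@@H](C#CCO[Si](C)(C)C(C)(C)C)[C@@H]1[C@H](OC(=O)/C=C/C)C[C@@]2(C)OC(SC)=CC2=O | intermediate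
38 | (1R)-1-[(2R,3S)-2-(3-hydroxyprop-1-yn-1-yl)-4-methylidene-5-oxooxolan-3-yl]-2-[(2R)-2-methyl-5-(methylsulfanyl)-3-oxo-2,3-dihydrofuran-2-yl]ethyl (2E)-but-2-enoate | C=C1C(=O)O[C@@H](C#CCO)[C@@H]1[C@H](OC(=O)/C=C/C)C[C@@]2(C)OC(SC)=CC2=O | intermediate
39 | tributyltin hydride | CCCC[SnH](CCCC)CCCC | starting material
40 | (1R)-1-{(2R,3S)-2-[(1Z)-3-hydroxy-2-(tributylstannyl)prop-1-en-1-yl]-4-methylidene-5-oxooxolan-3-yl}-2-[(2R)-2-methyl-5-(methylsulfanyl)-3-oxo-2,3-dihydrofuran-2-yl]ethyl (2E)-but-2-enoate | C=C1C(=O)O[C@@H](/C=C(/CO)[Sn](CCCC)(CCCC)CCCC)[C@@H]1[C@H](OC(=O)/C=C/C)C[C@@]2(C)OC(SC)=CC2=O | intermediate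
41 | CNP0225232.1, (4Z,6S,7S,8R,10R)-8-[(2E)-but-2-enoyloxy]-15-hydroxy-1-oxo-3,10-epoxygermacra-2,4,11(13)-trien-12,6-olide | C=C1C(=O)O[C@H]2/C=C(/CO)C3=CC(=O)[C@@](C)(C[C@@H](OC(=O)/C=C/C)[C@H]12)O3 | target

**Step count and risks**

Total step count: 20. Longest linear sequence: 13 steps (steps 1–8, then 16–20).

Steps most likely to fail:

1. Step 20 (ring closure at C3–C4). Oligomerisation may outrun closure of the strained ring, the alkenylstannane may lose tin by protonation or homocouple on copper, and insertion into the C3–S bond may be slow. Fallback, setting out from 30 and 18 and coming back at 41: the C3–C4 bond is made between fragments and the ring is closed at C7–C8 instead.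
   - Butenolide 30 would be desilylated (HF·pyridine) to the propargylic alcohol F1.
   - Hydrostannation ([Cp*RuCl]4, Bu3SnH) would give the (Z)-alkenylstannane F2, and TBSCl/imidazole the silyl ether F3.
   - Intermolecular coupling of F3 with aldehyde 18 under the same Pd2(dba)3/tri(2-furyl)phosphine/copper thiophene-2-carboxylate conditions, without dilution, would give the coupled furanone aldehyde F4.
   - DDQ would free the C13 alcohol F5, and PPh3/NBS at low temperature would give the allylic bromide F6.
   - Intramolecular 2-(alkoxycarbonyl)allylation of the aldehyde with CrCl2 (divalent chromium) in THF at high dilution would close the ring to the macrocyclic alcohol F7.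
   - Crotonic anhydride/DMAP would give the crotonate F8, and HF·pyridine would give 41.

2. Step 16 (Barbier union). Facial selectivity at C7 may be poor because the alkynyl group on C6 is slim, the aldehyde face may be poorly selected, and the allylzinc may be lost by protonation or by ring-opening β-elimination of the lactone oxygen. Fallback, setting out from 33 and coming back at 35: the zinc reagent is replaced by a preformed allylboron reagent with a tighter chair transition state.
   - Bromide 33 would be borylated (B2pin2, Pd2(dba)3 cat., toluene, 50 °C) to the allylboronate F9.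
   - F9 and aldehyde 18 in toluene with Sc(OTf)3 (cat.) would give the O-boryl adduct F10.
   - Hydrolysis at pH 7 would give 35.

3. Step 12 (enantioselective alkynylation). Face selection on the β-iodo enal may be low or of the opposite sense, and methyl transfer from zinc may compete. Fallback, setting out from 25 and coming back at 28: the centre is set by reduction instead of addition.
   - The lithium acetylide of 26 (n-BuLi, THF, −78 °C) would add to 25 to give the racemic alcohol F11.
   - MnO2 would give the alkynyl alkenyl ketone F12.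
   - Corey–Bakshi–Shibata reduction with the (R)-methyl oxazaborolidine and catecholborane at low temperature would give 28, on the premise that the iodoalkenyl arm acts as the large group.

**Further compounds**

F1 | step 20 | (5R)-5-(3-hydroxyprop-1-yn-1-yl)-3-{[(4-methoxyphenyl)methoxy]methyl}furan-2(5H)-one | O=C1O[C@@H](C#CCO)C=C1COCc1ccc(OC)cc1
F2 | step 20 | (5R)-5-[(1Z)-3-hydroxy-2-(tributylstannyl)prop-1-en-1-yl]-3-{[(4-methoxyphenyl)methoxy]methyl}furan-2(5H)-one | O=C1O[C@@H](/C=C(/CO)[Sn](CCCC)(CCCC)CCCC)C=C1COCc1ccc(OC)cc1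
F3 | step 20 | tert-butyldimethylsilyl ether of F2 at the C15 hydroxyl | O=C1O[C@@H](/C=C(/CO[Si](C)(C)C(C)(C)C)[Sn](CCCC)(CCCC)CCCC)C=C1COCc1ccc(OC)cc1
F4 | step 20 | C3–C4 coupled furanone aldehyde (C8 aldehyde, C15 silyl ether, C13 PMB ether, butenolide intact, 4Z) | O=C1O[C@@H](/C=C(/CO[Si](C)(C)C(C)(C)C)C2=CC(=O)[C@@](C)(CC=O)O2)C=C1COCc1ccc(OC)cc1
F5 | step 20 | C13 alcohol obtained from F4 | O=C1O[C@@H](/C=C(/CO[Si](C)(C)C(C)(C)C)C2=CC(=O)[C@@](C)(CC=O)O2)C=C1CO
F6 | step 20 | C13 allylic bromide obtained from F5 | O=C1O[C@@H](/C=C(/CO[Si](C)(C)C(C)(C)C)C2=CC(=O)[C@@](C)(CC=O)O2)C=C1CBr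
F7 | step 20 | macrocyclic C8 alcohol with C15 silyl ether (4Z,6S,7S,8R,10R) | C=C1C(=O)O[C@H]2/C=C(/CO[Si](C)(C)C(C)(C)C)C3=CC(=O)[C@@](C)(C[C@@H](O)[C@H]12)O3
F8 | step 20 | C8 (E)-crotonate of F7 | C=C1C(=O)O[C@H]2/C=C(/CO[Si](C)(C)C(C)(C)C)C3=CC(=O)[C@@](C)(C[C@@H](OC(=O)/C=C/C)[C@H]12)O3
F9 | step 16 | (5R)-5-[3-(tert-butyldimethylsilyloxy)prop-1-yn-1-yl]-3-[(4,4,5,5-tetramethyl-1,3,2-dioxaborolan-2-yl)methyl]furan-2(5H)-one | O=C1O[C@@H](C#CCO[Si](C)(C)C(C)(C)C)C=C1CB1OC(C)(C)C(C)(C)O1
F10 | step 16 | O8-pinacolboryl ether of 35 | C=C1C(=O)O[C@@H](C#CCO[Si](C)(C)C(C)(C)C)[C@@H]1[C@H](OB3OC(C)(C)C(C)(C)O3)C[C@@]2(C)OC(SC)=CC2=O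
F11 | step 12 | racemic (2Z)-7-(tert-butyldimethylsilyloxy)-2-iodo-1-[(4-methoxyphenyl)methoxy]hept-2-en-5-yn-4-ol | OC(C#CCO[Si](C)(C)C(C)(C)C)/C=C(\I)COCc1ccc(OC)cc1
F12 | step 12 | (2Z)-7-(tert-butyldimethylsilyloxy)-2-iodo-1-[(4-methoxyphenyl)methoxy]hept-2-en-5-yn-4-one | O=C(C#CCO[Si](C)(C)C(C)(C)C)/C=C(\I)COCc1ccc(OC)cc1
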